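The data stem from a simulated flask on assumed constants, noise included.

The slow stretch was what I had to reckon with: in the north run the readings of complex with one exchanged went from 24.0% at 1.67 d down to 14.6% at 8.00 d, and the asked times lie further along that stretch.

the same everywhere: starting complex 0.010 M
- north: incoming ligand 0.34 equiv; leaving ligand 5 equiv; run made earlier
- east: incoming ligand 0.75 equiv; leaving ligand 5 equiv; run made earlier
- autumn: incoming ligand 0.500 equiv; leaving ligand 5.00 equiv; time 10 d
- dusk: incoming ligand 0.500 equiv; leaving ligand 5.00 equiv; time 15 d
- summer: incoming ligand 0.500 equiv; leaving ligand 5.00 equiv; time 20 d

| run | time / d | complex with one exchanged / % | starting complex / % |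
|---|---|---|---|
| north | 0.500 | 20.0 | 75.0 |
| north | 1.67 | 24.0 | 69.2 |
| north | 3.00 | 20.7 | 63.8 |
| north | 4.00 | 20.0 | 63.6 |
| north | 6.00 | 15.4 | 59.3 |
| north | 8.00 | 14.6 | 57.8 |
| east | 1.25 | 35.9 | 45.1 |
| east | 2.50 | 35.6 | 40.4 |
| east | 4.00 | 34.6 | 35.4 |
| east | 5.00 | 33.3 | 30.6 |
| east | 6.00 | 31.9 | 32.5 |
| east | 8.00 | 29.4 | 28.1 |

(each reading ± 1 percentage point)

- percent here means starting complex units held: one side product counts as two

* which of the two there is more of at the end, counted by the starting complex in each, autumn (complex with one exchanged / side product)
* which of the two there is more of at the end, counted by the starting complex in each, dusk (complex with one exchanged / side product)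
* which of the two there is more of at the end, counted by the starting complex in each, summer (complex with one exchanged / side product)
* final complex with one exchanged, as a percentage of the starting complex charged, in autumn
* final complex with one exchanged, as a percentage of the starting complex charged, in dusk
* final complex with one exchanged, as a percentage of the starting complex charged, in summer

1. In north, the gap between starting complex and complex with one exchanged read 45 percentage points at 1.67 d and 43 points at 8.00 d, level within the scatter. So I took one of each to be lost at each turn into side product.

2. A steady gap and a loss proportional to both amounts make the logarithm of their ratio climb in a straight line, with a slope proportional to the gap. North gave 0.0503 d⁻¹ powers of ten per whole charge of gap.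

3. Incoming ligand is the limiting reagent here. The autumn charge lies 0.390 of the way from north to east, so at 8.00 d I interpolated starting complex 46.2%, complex with one exchanged 20.4%, and a gap of 26 points.

4. My number is the lead: the powers of ten by which starting complex stands above complex with one exchanged. It folds charge, rate and time together, and it came to 0.382 at 10 d, 0.447 at 15 d and 0.512 at 20 d.

5. Turned back from powers of ten, the lead is the ratio of the two amounts, so complex with one exchanged is the gap divided by that ratio less one: 18.3%, 14.4% and 11.5%. I booked the remainder as side product, 37.4% in autumn, already more than complex with one exchanged.

6. Was one number enough? Not in east, where the gap fell from 4.8 points to −1.3 points, further than in north. The autumn charge lies nearer north, so I kept it.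

The forecast, in which exchange “equilibrates within about 2 d”, also put side product ahead but stood higher than mine, at 20%, 16.5% and 14%.

    starting complex + incoming ligand ⇌ leaving ligand + complex with one exchanged (K = 30.2, k = 20.9 L mol⁻¹ h⁻¹)
    starting complex + complex with one exchanged → side product (k = 0.545 L mol⁻¹ h⁻¹)
    complex with one exchanged + incoming ligand ⇌ leaving ligand + complex with two exchanged (K = 13.0, k = 17.3 L mol⁻¹ h⁻¹)
    2 incoming ligand → self-condensation product (k = 0.204 L mol⁻¹ h⁻¹)
    leaving ligand → by-product carried off (k = 0.0288 h⁻¹)

Complex with one exchanged ended at 18.9% in autumn, 14.7% in dusk and 11.6% in summer, against side product at 32.3%, 40.9% and 47.0%; the autumn lead stood at 0.341 against my 0.382. In autumn, complex with one exchanged was made 1.01 times as fast as it was used up at 1.03 d, each step taken net, but at 10.0 d that ratio was 0.0147. Its forward use into side product then ran 84 times its forward use by the second exchange. For the neighbour charged with 0.850 equiv, at 1.24 on my scale, the lead reckoned the same way is −0.212, and in that flask it is −0.112, with complex with one exchanged at 29.3%, above side product at 27.7%.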